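Begin with the easy step: the growth step and the death step both run on living end times free monomer, so their rates keep one fixed ratio at every moment.

free monomer 25 mM; initiator 50 µM; time 40 h

    free monomer + initiator → living end + monomer in chains (k1 = 0.0368 L mol⁻¹ min⁻¹)
    free monomer + living end → monomer in chains + living end, rate k2*[living end]*[free monomer] (k2 = 81.6 L mol⁻¹ min⁻¹)
    monomer in chains → over-reaction product (k3 = 4.02 × 10⁻⁶ min⁻¹)
    living end + free monomer → dead end (k4 = 0.0864 L mol⁻¹ min⁻¹)

- the average divides the monomer in chains by the number of chains begun, living and dead together
- run time (flask): 40 h

1. average number of monomer units in a chain (chains begun, living or dead) at 40 h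
2. part of the free monomer that has reacted at 40 h

Call ν = 944 the chain allowance, the free monomer taken up by growth per dead end formed, known as the kinetic chain length. Divide reacted monomer by ν for the dead ends, then add the living ends for the chains begun.

Next, find the living ends. Starting (constant s) and death (constant d) both carry free monomer, so it cancels from their contest, and by my reckoning the living end in this flask peaks at the initiator charge times (s/d)^(d/(d−s)), which is 11.3 µM.

Hold the living end at that peak. Free monomer then falls pseudo-first-order at 0.0554 h⁻¹, giving 89.1% reacted at 40 h. Count reacted monomer as monomer in chains, since the over-reaction constant times the run is small, at 0.965%. The average is then 638.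

The weak link is the opening, when living ends are still rising. At the starting feed the peak takes 4.10 h to fill, so strike that time from the run. My numbers become 86.3% and 632.

The forecast gives 86%, close to mine, and 655, above mine, reasoning that “Termination runs at about the same pace as initiation because both scale with free monomer”.

For the flask the simulation gives 655 and 85.7%. In the flask at 13.5 h the growth step takes free monomer 910 times as fast as the starting step. In this flask ν turns the reacted monomer into 22.7 µM of dead ends, against 22.6 µM in the table, and adding 9.84 µM of living ends gives an average of 659. In the neighbour charged with 10 mM of free monomer, 81.4% reacted gives 8.62 µM of dead ends, and with 11.0 µM of living ends an average of 415, where the simulation has 413.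

The numbers are invented; the rest is arithmetic.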